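Remark on the chemistry: the target is achiral (no stereocentre, freely rotating diaryl ethers), so no step has to set configuration. Silyl enol ether 2 is expected as a mixture of double-bond isomers (E drawn); this does not matter, because that double bond becomes the central single bond of diene 4.

## Analysis of the target

The target 33 is 4-bromo-2-[4-(3,5-dihydroxyphenoxy)-3,5-dihydroxyphenoxy]benzene-1,3,5-triol: three benzene rings in a row, joined by two diaryl ether oxygens, with seven free phenols and one bromine. Ring A (atoms a1–a6) has hydroxyls on a1 and a3, the ether oxygen on a5 and hydrogens on a2, a4 and a6. Ring B (b1–b6) carries the oxygen to ring A on b1, hydroxyls on b2 and b6, and the oxygen to ring C on b4. Ring C (c1–c6) carries that oxygen on c1, hydroxyls on c2, c4 and c6, and bromine on c3. There is no stereocentre and no hindered axis, so the problem is connectivity and regiochemistry only. The free polyphenol is easily oxidised in air, especially as a phenoxide. The bromine would be lost on hydrogenolysis or halogen–metal exchange and can migrate on such an electron-rich ring in strong protic acid. The difficulty is twofold: both ether oxygens sit on carbons flanked by two ortho oxygens (b1 and c1), the worst case for copper-mediated or SNAr ether formation, and bromine must enter one ring only although all three are similarly activated. The strategy rests on ring A: the array a6–a1–a2–a3 with oxygen on a1 and a3 is an acetoacetate-derived dioxygenated diene, and a4–a5 is an alkyne with the ether oxygen on a5 and a removable ester on a4, which lies between two oxygen-bearing carbons.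

## Retrosynthetic reasoning

**33 to 32.** The last operation is cleavage of seven methyl ethers of the heptamethyl ether 32. Methyl ethers are chosen because they survive organolithium reagents, fluoride, hot alkali and hydrogenolysis. Benzyl ethers are excluded at this stage because their hydrogenolysis would also remove the bromine. The forward step must break only alkyl–oxygen bonds and leave both aryl–O–aryl bonds and the C–Br bond.

**32 to 26 and 30.** The b4–O bond is cut. Carbon b4 has hydrogen neighbours (b3, b5), so it can be one end of an aryne 31 across b3–b4, released from silyl triflate 26. The methoxy group on b2 polarises that aryne so that an oxygen nucleophile bonds to b4 and the proton ends on b3. The nucleophile is bromophenol 30, whose hindered oxygen (c1, between two methoxy groups) adds to the aryne with little steric penalty. This is convergent, and bromine arrives only after every reductive and organolithium step is over.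

**30 to 28 to 27.** Bromine is placed at the aldehyde stage, on 27, where the ring is less oxidisable and all directing effects point to one carbon. The formyl group of 28 is then exchanged for hydroxyl by Baeyer–Villiger oxidation through formate 29.

**26 to 19.** Silyl triflate 26 comes from o-silylphenol 25, which comes from carbamate 24, made from carbamate 20 of phenol 19. The C–Si bond is cut at b3, the position between the carbamate oxygen and a methoxy group, which is the most acidic C–H of the molecule; directed metalation (via 21, 22, 23) has to distinguish it from the ring A positions between two ether oxygens.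

**19 to 15.** Phenol 19 arises from benzyl ether 18 by hydrogenolysis, 18 from resorcinol 17 by methylation, and 17 from resorcylate 15 by hydrolysis and loss of CO2 through acid 16. The ester sits on a4, between two oxygenated carbons, which is exactly the arrangement that decarboxylates readily.

**15 to 4 and 12 (key disconnection).** Ring A is cut at a5–a6 and a3–a4. This gives diene 4 (a6, a1, a2, a3 with both oxygens) and aryloxypropiolate 12 (a5 with the ether oxygen, a4 with the ester). It is cut here, and not at the a5–O bond, because that bond joins two aromatic carbons only after the ring exists; before that, the hindered oxygen is attached to an sp carbon. The forward reaction must join the CH2 end of 4 to the oxygen-bearing carbon of 12 and aromatise without expelling the aryloxy group.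

**12 to 7 and 8.** Propiolate 12 comes from lithium acetylide 11, which comes from dichlorovinyl ether 10. Ether 10 is made from hindered phenol 7 and trichloroethylene 8 through dichloroacetylene 9. The hindered C–O bond is therefore formed by addition of a phenoxide to a linear sp carbon, where the two flanking methoxy groups hardly interfere.

**7 to 5, and 4 to 1.** Phenol 7 is the monobenzyl ether of hydroquinone 6, obtained by reduction of quinone 5; the two hydroxyls differ in hindrance and acidity. Diene 4 is reached from methyl acetoacetate 1 by two silylations through 2 and dienolate 3.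

## Alternatives that were turned down

**Alternative 1:** Ring B is disconnected at the bond between its ring A-bearing carbon and a neighbouring hydroxyl carbon, giving the open-chain methyl (2E)-3-(3-bromo-2,4,6-trimethoxyphenoxy)-6-(3,5-dimethoxyphenoxy)-5-oxohex-2-enoate A2. In the forward key step a strong non-nucleophilic base deprotonates the aryloxymethyl carbon, which attacks the ester; the ring closes and tautomerises to 5-(3-bromo-2,4,6-trimethoxyphenoxy)-2-(3,5-dimethoxyphenoxy)benzene-1,3-diol A1.
- For it: both ether bonds are made on non-aromatic carbons, the ring B hydroxyls emerge free, and only five methyl ethers remain. On convergence and step economy it is stronger than the chosen route.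
- Against it: the ketone of A2 has a second, more acidic methylene (between the ketone and the enol ether double bond). Its carbanion cannot close a six-membered ring and can expel the ring C phenoxide by β-elimination. Only the E isomer of the enoate can cyclise. The hindered bromophenol 30 would have to be added to an activated alkyne or allene beforehand.
- In its place the chosen strategy offers a ring closure whose orientation is fixed by polarisation alone, with no competing enolisation site and no leaving group β to a carbanion.

**Alternative 2:** Ring C is disconnected into 4-chloro-2-[4-(3,5-dimethoxyphenoxy)-3,5-dimethoxyphenoxy]-3-(propan-2-yloxy)cyclobut-2-en-1-one A4 and tributyl(1-ethoxyethenyl)stannane A5. A palladium-catalysed Stille coupling gives a 4-alkenylcyclobutenone, which opens thermally to a dienylketene and closes by 6π electrocyclisation to 2-[4-(3,5-dimethoxyphenoxy)-3,5-dimethoxyphenoxy]-5-ethoxy-3-isopropoxyphenol A3.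
- For it: the hindered c1–O bond comes from addition–elimination on a squaric ester, the ring-forming sequence is well established for alkoxy-substituted cyclobutenones, and the product has one free phenol that could direct bromination. On precedent for the ring-forming event it is stronger than the chosen route.
- Against it: A4 needs several steps, including a regioselective carbonyl reduction and a chlorination. A stoichiometric tin reagent is used. Three kinds of alkyl ether must be cleaved at the end. Bromine must be introduced late on a molecule with three electron-rich rings. It also presupposes phenol 19, so the hindered b1–O–a5 ether remains unsolved.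
- The chosen strategy builds exactly that ether, uses inexpensive reagents, and brings bromine in with a pre-brominated fragment.

**Alternative 3:** Ring C is disconnected at two C–C bonds into dimethyl 2-[4-(3,5-dimethoxyphenoxy)-3,5-dimethoxyphenoxy]propanedioate A7 and dimethyl 3-oxopentanedioate A8. An alkoxide base under heating effects a double Claisen condensation to dimethyl 5-[4-(3,5-dimethoxyphenoxy)-3,5-dimethoxyphenoxy]-2,4,6-trihydroxybenzene-1,3-dicarboxylate A6.
- For it: the reagents are cheap, the c1–O bond is a simple alkylation of phenol 19 with a halomalonate, and ring C appears with three free hydroxyls, so fewer ethers must be cleaved. In these respects it is stronger.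
- Against it: a 2-substituted malonate is a poor partner in this condensation (steric hindrance, retro-Claisen, self-condensation of A8). Two ester groups must be removed. Monobromination of a free phloroglucinol ring is hard to stop at one bromine. Phenol 19 is again required.
- The chosen strategy gives a better-controlled ring formation, an unambiguous bromine position, and a solution to the ring A–ring B ether that this route only assumes.

Key step: step 7

## Route

Step 1
Reactants: 1 methyl acetoacetate
Product: 2 methyl (2E)-3-(trimethylsilyloxy)but-2-enoate (E/Z mixture expected)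
Conditions: Me3SiCl, Et3N, hexane, rt
Reagents that add atoms: chlorotrimethylsilane, C[Si](C)(C)Cl
Why: O-silylation of the enolised β-keto ester with a silyl chloride and an amine base is the standard first stage of the preparation of 1,3-bis(silyloxy)dienes; the salt is removed by filtration without aqueous work-up.

Step 2
Reactants: 2 methyl (2E)-3-(trimethylsilyloxy)but-2-enoate
Product: 4 (1Z)-1-methoxy-1,3-bis(trimethylsilyloxy)buta-1,3-diene, via lithium dienolate 3 (not isolated)
Conditions: LiN(iPr)2, THF, −78 °C; Me3SiCl, −78 °C → rt; non-aqueous work-up
Reagents that add atoms: chlorotrimethylsilane, C[Si](C)(C)Cl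
Why: Kinetic γ-deprotonation of the methyl group gives the extended ester dienolate, which is silylated on oxygen to the ketene acetal; this is the established route to this diene, which is used at once because it is sensitive to moisture.

Step 3
Reactants: 5 2,6-dimethoxy-1,4-benzoquinone
Product: 6 2,6-dimethoxybenzene-1,4-diol
Conditions: Na2S2O4, H2O/EtOAc, rt, argon
Reagents that add atoms: none
Why: Dithionite reduction of a benzoquinone to its hydroquinone is fast and clean; the air-sensitive product is carried on directly.

Step 4
Reactants: 6 2,6-dimethoxybenzene-1,4-diol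
Product: 7 4-(benzyloxy)-2,6-dimethoxyphenol
Conditions: BnBr (1.0 equiv), K2CO3, acetone, rt → 40 °C, argon
Reagents that add atoms: benzyl bromide, BrCc1ccccc1
Why: Williamson etherification; the hydroxyl meta to the two methoxy groups is the more acidic and the less hindered one, while the other is flanked by and hydrogen-bonded to two methoxy groups, so one equivalent of alkylating agent should go to the former.

Step 5
Reactants: 7 4-(benzyloxy)-2,6-dimethoxyphenol; 8 trichloroethylene
Product: 10 5-(benzyloxy)-2-{[(E)-1,2-dichloroethenyl]oxy}-1,3-dimethoxybenzene, via dichloroacetylene 9 (not isolated)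
Conditions: K2CO3, DMF, 70 °C, closed vessel under argon
Reagents that add atoms: none
Why: Base eliminates HCl from trichloroethylene to dichloroacetylene, and the phenoxide adds anti across the linear alkyne to give the (E)-1,2-dichlorovinyl aryl ether, a known preparation of such ethers from phenols. Attack on an sp carbon is barely slowed by the two ortho methoxy groups.

Step 6
Reactants: 10 5-(benzyloxy)-2-{[(E)-1,2-dichloroethenyl]oxy}-1,3-dimethoxybenzene
Product: 12 methyl 3-[4-(benzyloxy)-2,6-dimethoxyphenoxy]prop-2-ynoate, via lithium acetylide 11 (not isolated)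
Conditions: n-BuLi (2.3 equiv), THF, −78 → −40 °C; ClCO2Me (excess), −78 → 0 °C
Reagents that add atoms: methyl chloroformate, COC(=O)Cl
Why: Deprotonation, loss of LiCl and chlorine–lithium exchange convert a 1,2-dichlorovinyl ether into the lithium aryloxyacetylide (the known route to aryl ynol ethers), which is acylated by the chloroformate. The benzyl and methyl ethers are inert to n-BuLi at this temperature.

Step 7
Reactants: 4 (1Z)-1-methoxy-1,3-bis(trimethylsilyloxy)buta-1,3-diene; 12 methyl 3-[4-(benzyloxy)-2,6-dimethoxyphenoxy]prop-2-ynoate
Product: 15 methyl 2-[4-(benzyloxy)-2,6-dimethoxyphenoxy]-4,6-dihydroxybenzoate, via cycloadduct 13 (not isolated), via silyl ether 14 (not isolated)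
Conditions: 4 (2.5 equiv), toluene, 90 °C, sealed tube; then 1 M HCl, THF, 0 °C → rt
Reagents that add atoms: none
Why: Proposed new method: the closest known reaction type is the cycloaddition–aromatisation of 1-alkoxy-1,3-bis(silyloxy)buta-1,3-dienes with alkyl-substituted alkynoates to 6-substituted 2,4-dihydroxybenzoates, and a 3-aryloxypropiolate has not been shown as the dienophile. In 12 the ester makes the oxygen-bearing carbon the acceptor (β) carbon and the ether oxygen makes the ester-bearing carbon the electron-rich end, while in 4 the CH2 terminus is the most nucleophilic carbon and the ketene acetal carbon becomes an oxocarbenium centre once that terminus has reacted. The bonds a6–a5 and then a4–a3 therefore form in one orientation only, either in a concerted asynchronous Diels–Alder transition state or stepwise by Mukaiyama–Michael addition and Claisen-type closure of the allenyl ester enolate onto the oxocarbenium ion; in both descriptions ring A closes as a six-membered ring by a [4+2] mode (6-endo in the stepwise picture). Cycloadduct 13 is a cyclohexa-1,4-diene with a mixed methyl silyl ketal at a3; it loses MeOSiMe3 and enolises to the aromatic silyl ether 14, and dilute acid frees the second phenol. The selectivity needed is regiochemical and chemoselective: the orientation follows from the matched polarisation just described, and aromatisation can only take the ketal route because the aryloxy group sits on an sp2 carbon and cannot be expelled, so the hindered diaryl ether stays. The only stereocentre formed, the ketal carbon of 13, is racemic and disappears on aromatisation. The donor oxygen lowers dienophilicity, which is met by heat and an excess of 4; catalytic Me3SiOTf at low temperature is the reserve within the same strategy.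

Step 8
Reactants: 15 methyl 2-[4-(benzyloxy)-2,6-dimethoxyphenoxy]-4,6-dihydroxybenzoate
Product: 17 5-[4-(benzyloxy)-2,6-dimethoxyphenoxy]benzene-1,3-diol, via carboxylic acid 16 (not isolated)
Conditions: KOH, H2O/MeOH, reflux, argon; then HCl to pH 2, 80 °C
Reagents that add atoms: none
Why: Saponification followed by protodecarboxylation; a benzoic acid with oxygen on both ortho carbons and the para carbon is protonated easily at the ipso carbon and loses CO2 on warming in acid. The benzyl ether and the diaryl ether are stable to alkali and dilute acid.

Step 9
Reactants: 17 5-[4-(benzyloxy)-2,6-dimethoxyphenoxy]benzene-1,3-diol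
Product: 18 5-(benzyloxy)-2-(3,5-dimethoxyphenoxy)-1,3-dimethoxybenzene
Conditions: MeI, K2CO3, acetone, 50 °C
Reagents that add atoms: iodomethane, CI
Why: Williamson O-methylation of both phenols with a weak base in acetone, conditions under which O-alkylation of resorcinols dominates over C-alkylation.

Step 10
Reactants: 18 5-(benzyloxy)-2-(3,5-dimethoxyphenoxy)-1,3-dimethoxybenzene
Product: 19 4-(3,5-dimethoxyphenoxy)-3,5-dimethoxyphenol
Conditions: H2 (1 atm), Pd/C, EtOAc/MeOH, rt
Reagents that add atoms: none
Why: Hydrogenolysis of the benzyl ether; methyl ethers and the diaryl ether are inert, and no halogen is present yet.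

Step 11
Reactants: 19 4-(3,5-dimethoxyphenoxy)-3,5-dimethoxyphenol
Product: 20 4-(3,5-dimethoxyphenoxy)-3,5-dimethoxyphenyl N-(propan-2-yl)carbamate
Conditions: iPrNCO, Et3N (cat.), CH2Cl2, rt
Reagents that add atoms: isopropyl isocyanate, CC(C)N=C=O
Why: Base-catalysed addition of the unhindered phenol to an isocyanate gives the N-monoalkyl carbamate, a strong ortho-directing group that can later be removed under mild basic conditions.

Step 12
Reactants: 20 4-(3,5-dimethoxyphenoxy)-3,5-dimethoxyphenyl N-(propan-2-yl)carbamate
Product: 24 4-(3,5-dimethoxyphenoxy)-3,5-dimethoxy-2-(trimethylsilyl)phenyl N-(propan-2-yl)carbamate, via N-silyl carbamate 21 (not isolated), via aryllithium 22 (not isolated), via disilyl carbamate 23 (not isolated)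
Conditions: TBSOTf, TMEDA, Et2O, 0 °C → rt; n-BuLi, TMEDA, −78 °C; Me3SiCl, −78 °C → rt; aq. NaHSO4 work-up
Reagents that add atoms: chlorotrimethylsilane, C[Si](C)(C)Cl
Why: Directed ortho-metalation of an in situ N-silylated aryl carbamate followed by C-silylation is an established entry to o-silylaryl carbamates. The two equivalent positions b3/b5 lie between the carbamate oxygen and a methoxy group and are lithiated at −78 °C much faster than the ring A positions, which are activated by ether oxygens only. The N-silyl group is lost on acidic work-up.

Step 13
Reactants: 24 4-(3,5-dimethoxyphenoxy)-3,5-dimethoxy-2-(trimethylsilyl)phenyl N-(propan-2-yl)carbamate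
Product: 26 4-(3,5-dimethoxyphenoxy)-3,5-dimethoxy-2-(trimethylsilyl)phenyl trifluoromethanesulfonate, via silylphenol 25 (not isolated)
Conditions: DBU, Et2NH, MeCN, 40 °C; then PhNTf2, rt
Reagents that add atoms: N-phenylbis(trifluoromethanesulfonimide), O=S(=O)(N(c1ccccc1)S(=O)(=O)C(F)(F)F)C(F)(F)F
Why: The N–H carbamate is cleaved by E1cB elimination to the phenoxide and isopropyl isocyanate (trapped by diethylamine), and the phenoxide is triflated in the same flask, so the protodesilylation-prone o-silylphenol is never isolated; this is the known one-pot conversion to o-silylaryl triflates.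

Step 14
Reactants: 27 2,4,6-trimethoxybenzaldehyde
Product: 28 3-bromo-2,4,6-trimethoxybenzaldehyde
Conditions: NBS (1.0 equiv), MeCN, 0 °C → rt
Reagents that add atoms: N-bromosuccinimide, O=C1CCC(=O)N1Br
Why: Electrophilic aromatic bromination; the free ring position is ortho to two methoxy groups, para to the third and meta to the formyl group, so all directing effects converge. The first bromine and the aldehyde temper the ring against a second substitution.

Step 15
Reactants: 28 3-bromo-2,4,6-trimethoxybenzaldehyde
Product: 30 3-bromo-2,4,6-trimethoxyphenol, via aryl formate 29 (not isolated)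
Conditions: mCPBA, CH2Cl2, 0 °C → rt; aq. Na2S2O3/NaHCO3 wash; then Et3N (cat.), MeOH, rt
Reagents that add atoms: 3-chloroperoxybenzoic acid, OOC(=O)c1cccc(Cl)c1
Why: Baeyer–Villiger oxidation of an electron-rich benzaldehyde proceeds by aryl migration to the aryl formate, which is methanolysed to the phenol. Excess peracid is destroyed before the oxidisable phenol is set free.

Step 16
Reactants: 26 4-(3,5-dimethoxyphenoxy)-3,5-dimethoxy-2-(trimethylsilyl)phenyl trifluoromethanesulfonate; 30 3-bromo-2,4,6-trimethoxyphenol
Product: 32 2-bromo-4-[4-(3,5-dimethoxyphenoxy)-3,5-dimethoxyphenoxy]-1,3,5-trimethoxybenzene, via aryne 31 (not isolated)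
Conditions: CsF (3 equiv), MeCN, rt
Reagents that add atoms: none
Why: Fluoride-induced 1,2-elimination of an o-silylaryl triflate gives the aryne, and phenols add to arynes under these conditions to give diaryl ethers. The methoxy group next to the aryne directs the phenoxide to the distal carbon b4, as for 3-alkoxyarynes, and the aryl anion is protonated at b3. The aryl bromide is inert to CsF, and the blocked ortho and para positions of 30 exclude C-arylation.

Step 17
Reactants: 32 2-bromo-4-[4-(3,5-dimethoxyphenoxy)-3,5-dimethoxyphenoxy]-1,3,5-trimethoxybenzene
Product: 33 4-bromo-2-[4-(3,5-dihydroxyphenoxy)-3,5-dihydroxyphenoxy]benzene-1,3,5-triol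
Conditions: BBr3 (excess), CH2Cl2, −78 °C → rt; then MeOH/H2O, 0 °C, argon
Reagents that add atoms: none
Why: Lewis-acid cleavage of aryl methyl ethers with BBr3 attacks only the methyl–oxygen bonds, leaving diaryl ethers and aryl bromides intact; this is the usual last step to brominated polyphenols. The product is worked up and purified with exclusion of air.

## Compound list

1 | methyl acetoacetate | COC(=O)CC(C)=O | starting material
2 | methyl (2E)-3-(trimethylsilyloxy)but-2-enoate (E/Z mixture expected, E drawn) | COC(=O)/C=C(\C)O[Si](C)(C)C | intermediate
3 | lithium (1E)-1-methoxy-3-(trimethylsilyloxy)buta-1,3-dien-1-olate | CO/C(O[Li])=C/C(=C)O[Si](C)(C)C | intermediate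
4 | (1Z)-1-methoxy-1,3-bis(trimethylsilyloxy)buta-1,3-diene | CO/C(O[Si](C)(C)C)=C/C(=C)O[Si](C)(C)C | intermediate
5 | 2,6-dimethoxy-1,4-benzoquinone | COC1=CC(=O)C=C(OC)C1=O | starting material
6 | 2,6-dimethoxybenzene-1,4-diol | COc1cc(O)cc(OC)c1O | intermediate
7 | 4-(benzyloxy)-2,6-dimethoxyphenol | COc1cc(OCc2ccccc2)cc(OC)c1O | intermediate
8 | trichloroethylene | ClC=C(Cl)Cl | starting material
9 | dichloroacetylene | ClC#CCl | intermediate
10 | 5-(benzyloxy)-2-{[(E)-1,2-dichloroethenyl]oxy}-1,3-dimethoxybenzene | Cl/C=C(/Cl)Oc1c(OC)cc(OCc2ccccc2)cc1OC | intermediate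
11 | lithium [4-(benzyloxy)-2,6-dimethoxyphenoxy]acetylide | [Li]C#COc1c(OC)cc(OCc2ccccc2)cc1OC | intermediate
12 | methyl 3-[4-(benzyloxy)-2,6-dimethoxyphenoxy]prop-2-ynoate | COC(=O)C#COc1c(OC)cc(OCc2ccccc2)cc1OC | intermediate
13 | methyl 2-[4-(benzyloxy)-2,6-dimethoxyphenoxy]-6-methoxy-4,6-bis(trimethylsilyloxy)cyclohexa-1,4-diene-1-carboxylate (racemic) | COC(=O)C1=C(Oc2c(OC)cc(OCc3ccccc3)cc2OC)CC(O[Si](C)(C)C)=CC1(OC)O[Si](C)(C)C | intermediate
14 | methyl 2-[4-(benzyloxy)-2,6-dimethoxyphenoxy]-6-hydroxy-4-(trimethylsilyloxy)benzoate | COC(=O)c1c(O)cc(O[Si](C)(C)C)cc1Oc1c(OC)cc(OCc2ccccc2)cc1OC | intermediate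
15 | methyl 2-[4-(benzyloxy)-2,6-dimethoxyphenoxy]-4,6-dihydroxybenzoate | COC(=O)c1c(O)cc(O)cc1Oc1c(OC)cc(OCc2ccccc2)cc1OC | intermediate
16 | 2-[4-(benzyloxy)-2,6-dimethoxyphenoxy]-4,6-dihydroxybenzoic acid | OC(=O)c1c(O)cc(O)cc1Oc1c(OC)cc(OCc2ccccc2)cc1OC | intermediate
17 | 5-[4-(benzyloxy)-2,6-dimethoxyphenoxy]benzene-1,3-diol | Oc1cc(O)cc(Oc2c(OC)cc(OCc3ccccc3)cc2OC)c1 | intermediate
18 | 5-(benzyloxy)-2-(3,5-dimethoxyphenoxy)-1,3-dimethoxybenzene | COc1cc(OC)cc(Oc2c(OC)cc(OCc3ccccc3)cc2OC)c1 | intermediate
19 | 4-(3,5-dimethoxyphenoxy)-3,5-dimethoxyphenol | COc1cc(OC)cc(Oc2c(OC)cc(O)cc2OC)c1 | intermediate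
20 | 4-(3,5-dimethoxyphenoxy)-3,5-dimethoxyphenyl N-(propan-2-yl)carbamate | COc1cc(OC)cc(Oc2c(OC)cc(OC(=O)NC(C)C)cc2OC)c1 | intermediate
21 | 4-(3,5-dimethoxyphenoxy)-3,5-dimethoxyphenyl N-(tert-butyldimethylsilyl)-N-(propan-2-yl)carbamate | COc1cc(OC)cc(Oc2c(OC)cc(OC(=O)N(C(C)C)[Si](C)(C)C(C)(C)C)cc2OC)c1 | intermediate
22 | 2-lithio derivative of 21 (lithium on b3) | COc1cc(OC)cc(Oc2c(OC)cc(OC(=O)N(C(C)C)[Si](C)(C)C(C)(C)C)c([Li])c2OC)c1 | intermediate
23 | 4-(3,5-dimethoxyphenoxy)-3,5-dimethoxy-2-(trimethylsilyl)phenyl N-(tert-butyldimethylsilyl)-N-(propan-2-yl)carbamate | COc1cc(OC)cc(Oc2c(OC)cc(OC(=O)N(C(C)C)[Si](C)(C)C(C)(C)C)c([Si](C)(C)C)c2OC)c1 | intermediate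
24 | 4-(3,5-dimethoxyphenoxy)-3,5-dimethoxy-2-(trimethylsilyl)phenyl N-(propan-2-yl)carbamate | COc1cc(OC)cc(Oc2c(OC)cc(OC(=O)NC(C)C)c([Si](C)(C)C)c2OC)c1 | intermediate
25 | 4-(3,5-dimethoxyphenoxy)-3,5-dimethoxy-2-(trimethylsilyl)phenol | COc1cc(OC)cc(Oc2c(OC)cc(O)c([Si](C)(C)C)c2OC)c1 | intermediate
26 | 4-(3,5-dimethoxyphenoxy)-3,5-dimethoxy-2-(trimethylsilyl)phenyl trifluoromethanesulfonate | COc1cc(OC)cc(Oc2c(OC)cc(OS(=O)(=O)C(F)(F)F)c([Si](C)(C)C)c2OC)c1 | intermediate
27 | 2,4,6-trimethoxybenzaldehyde | COc1cc(OC)c(C=O)c(OC)c1 | starting material
28 | 3-bromo-2,4,6-trimethoxybenzaldehyde | COc1cc(OC)c(C=O)c(OC)c1Br | intermediate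
29 | 3-bromo-2,4,6-trimethoxyphenyl formate | COc1cc(OC)c(OC=O)c(OC)c1Br | intermediate
30 | 3-bromo-2,4,6-trimethoxyphenol | COc1cc(OC)c(O)c(OC)c1Br | intermediate
31 | 4-(3,5-dimethoxyphenoxy)-3,5-dimethoxy-1,2-didehydrobenzene (aryne) | COC1=CC#CC(OC)=C1Oc1cc(OC)cc(OC)c1 | intermediate
32 | 2-bromo-4-[4-(3,5-dimethoxyphenoxy)-3,5-dimethoxyphenoxy]-1,3,5-trimethoxybenzene | COc1cc(OC)cc(Oc2c(OC)cc(Oc3c(OC)cc(OC)c(Br)c3OC)cc2OC)c1 | intermediate
33 | 4-bromo-2-[4-(3,5-dihydroxyphenoxy)-3,5-dihydroxyphenoxy]benzene-1,3,5-triol | Oc1cc(O)cc(Oc2c(O)cc(Oc3c(O)cc(O)c(Br)c3O)cc2O)c1 | target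

## Step count and least certain steps

Total step count: 17. Longest linear sequence: 13 steps (steps 3–13, 16 and 17, from quinone 5); steps 1–2 and 14–15 are side branches.

**Step 7 (key step, proposed new method).** The most likely failure is that cycloaddition is too slow, because the aryloxy donor raises the acceptor orbital of the alkyne. Thermal decay and silyl migration of the diene, or a [2+2]-type addition through its central carbon, could then outrun ring formation. Fallback by known chemistry: setting out from phenol 7, a copper-catalysed Ullmann-type O-arylation with commercial 1-bromo-3,5-dimethoxybenzene (COc1cc(Br)cc(OC)c1; CuI, picolinic acid, K3PO4, DMSO, 100 °C) should give diaryl ether 18 directly and rejoin the route there, replacing steps 5–9. It is held in reserve because a phenol flanked by two methoxy groups is a slow partner in such couplings. This fallback makes no compound outside the list (F0).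

**Step 16.** The hindered, only moderately nucleophilic phenoxide of 30 may capture the aryne too slowly, so that addition of fluoride, reaction with the solvent or oligomerisation of the aryne takes over. Fallback: setting out from phenol 19, the roles are reversed. Commercial 2-bromo-1,3,5-trimethoxybenzene (COc1cc(OC)c(Br)c(OC)c1) is iodinated with N-iodosuccinimide and catalytic CF3CO2H in MeCN to 2-bromo-4-iodo-1,3,5-trimethoxybenzene F1. The now unhindered phenol 19 is then coupled at the C–I bond only (CuI, picolinic acid, K3PO4, DMSO, 90 °C), returning to the route at 32 and bypassing steps 11–16.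

**Step 12.** Metalation may not be fully site-selective (lithiation of ring A between two ether oxygens), or the lithiated carbamate may rearrange by anionic ortho-Fries migration on warming. Fallback: setting out from phenol 19, the silicon is introduced without a directing group. Amine-catalysed ortho-bromination (NBS, cat. iPr2NH, CH2Cl2, 0 °C) should give 2-bromo-4-(3,5-dimethoxyphenoxy)-3,5-dimethoxyphenol F2. O-Silylation with (Me3Si)2NH then gives [2-bromo-4-(3,5-dimethoxyphenoxy)-3,5-dimethoxyphenoxy]trimethylsilane F3. Treatment with n-BuLi at −78 °C effects bromine–lithium exchange and migration of silicon from oxygen to carbon, and the resulting phenoxide of 25 is triflated in the same flask with Tf2O, returning to the route at 26.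

**Step 17.** Cleavage of seven ethers may stop short. In addition, the HBr released on aqueous quench may promote migration or loss of bromine on the phloroglucinol-type ring, and the product may oxidise in air. Fallback: setting out from 32, the ethers are cleaved by a non-protic silyl dealkylation. Me3SiI with 2,6-di-tert-butylpyridine in sulfolane at 60–80 °C should give the heptakis(trimethylsilyl) ether of the target F4, which is isolated under anhydrous conditions and methanolysed at neutral pH to 33.

**Step 4.** Alkylation may not discriminate fully between the two hydroxyls, may go on to the dibenzyl ether, or the hydroquinone may reoxidise under base. Fallback: setting out from hydroquinone 6, both hydroxyls are benzylated (excess BnBr, K2CO3, DMF) to 2,5-bis(benzyloxy)-1,3-dimethoxybenzene F5. The benzyl ether flanked by two methoxy groups, which is twisted out of conjugation and can chelate a Lewis acid, is then cleaved selectively (BCl3, 1 equiv, pentamethylbenzene, CH2Cl2, −78 °C), returning to the route at 7.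

## Further compounds

F0 | step 7 | none | none
F1 | step 16 | 2-bromo-4-iodo-1,3,5-trimethoxybenzene | COc1cc(OC)c(I)c(OC)c1Br
F2 | step 12 | 2-bromo-4-(3,5-dimethoxyphenoxy)-3,5-dimethoxyphenol | COc1cc(OC)cc(Oc2c(OC)cc(O)c(Br)c2OC)c1
F3 | step 12 | [2-bromo-4-(3,5-dimethoxyphenoxy)-3,5-dimethoxyphenoxy]trimethylsilane | COc1cc(OC)cc(Oc2c(OC)cc(O[Si](C)(C)C)c(Br)c2OC)c1
F4 | step 17 | heptakis(trimethylsilyl) ether of 33 | C[Si](C)(C)Oc1cc(O[Si](C)(C)C)cc(Oc2c(O[Si](C)(C)C)cc(Oc3c(O[Si](C)(C)C)cc(O[Si](C)(C)C)c(Br)c3O[Si](C)(C)C)cc2O[Si](C)(C)C)c1
F5 | step 4 | 2,5-bis(benzyloxy)-1,3-dimethoxybenzene | COc1cc(OCc2ccccc2)cc(OC)c1OCc1ccccc1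
A1 | alternative 1 | 5-(3-bromo-2,4,6-trimethoxyphenoxy)-2-(3,5-dimethoxyphenoxy)benzene-1,3-diol | COc1cc(OC)cc(Oc2c(O)cc(Oc3c(OC)cc(OC)c(Br)c3OC)cc2O)c1
A2 | alternative 1 | methyl (2E)-3-(3-bromo-2,4,6-trimethoxyphenoxy)-6-(3,5-dimethoxyphenoxy)-5-oxohex-2-enoate | COC(=O)/C=C(\CC(=O)COc1cc(OC)cc(OC)c1)Oc1c(OC)cc(OC)c(Br)c1OC
A3 | alternative 2 | 2-[4-(3,5-dimethoxyphenoxy)-3,5-dimethoxyphenoxy]-5-ethoxy-3-isopropoxyphenol | CCOc1cc(O)c(Oc2cc(OC)c(Oc3cc(OC)cc(OC)c3)c(OC)c2)c(OC(C)C)c1
A4 | alternative 2 | 4-chloro-2-[4-(3,5-dimethoxyphenoxy)-3,5-dimethoxyphenoxy]-3-(propan-2-yloxy)cyclobut-2-en-1-one (racemic) | CC(C)OC1=C(Oc2cc(OC)c(Oc3cc(OC)cc(OC)c3)c(OC)c2)C(=O)C1Cl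
A5 | alternative 2 | tributyl(1-ethoxyethenyl)stannane | CCCC[Sn](CCCC)(CCCC)C(=C)OCC
A6 | alternative 3 | dimethyl 5-[4-(3,5-dimethoxyphenoxy)-3,5-dimethoxyphenoxy]-2,4,6-trihydroxybenzene-1,3-dicarboxylate | COC(=O)c1c(O)c(Oc2cc(OC)c(Oc3cc(OC)cc(OC)c3)c(OC)c2)c(O)c(C(=O)OC)c1O
A7 | alternative 3 | dimethyl 2-[4-(3,5-dimethoxyphenoxy)-3,5-dimethoxyphenoxy]propanedioate | COC(=O)C(Oc1cc(OC)c(Oc2cc(OC)cc(OC)c2)c(OC)c1)C(=O)OC
A8 | alternative 3 | dimethyl 3-oxopentanedioate | COC(=O)CC(=O)CC(=O)OC
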